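**Retrosynthetic overview**
1. The target comes from acetylation of the erythro C7 alcohol. That alcohol comes from Mitsunobu inversion of the threo alcohol, and the C9 methyl comes from an acyl group (imide → CH2OH → CH2OTs → CH3).
2. Key C7–C8 bond: Evans boron aldol between an N-(aryloxyacetyl)oxazolidinone and 3,4,5-trimethoxybenzaldehyde. It sets C8 as in the target and gives C7 as the epimer that is inverted later.
3. The imide comes from the ring B/ring C phenol, ethyl bromoacetate and (S)-4-benzyloxazolidin-2-one.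
4. The ring B/ring C phenol comes from a Mitsunobu ether bond (inversion at C8') between an (S)-1-arylpropan-2-ol (aryl Grignard + (S)-propylene oxide) and (E)-4-propenyl-2,6-dimethoxyphenol.
5. No ring is formed. Rings A, B and C are bought and joined in the order C to B, then B to A.

Notation: C7 is the acetoxy-bearing benzylic carbon, C8 the adjacent aryloxy carbon, C9 its methyl carbon, and C8' the stereocentre between rings B and C. The given SMILES reads (7S,8R,8'R), which is erythro (anti) at C7/C8. ArBC = 4-[(2R)-2-{2,6-dimethoxy-4-[(E)-prop-1-enyl]phenoxy}propyl]-2,6-dimethoxyphenyl.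

Assumption: 4-bromo-2,6-dimethoxyphenol, (S)-propylene oxide, 4-allyl-2,6-dimethoxyphenol, ethyl bromoacetate, (S)-4-benzyloxazolidin-2-one and 3,4,5-trimethoxybenzaldehyde are taken as catalogue chemicals.

**Step 1**
Reactants: 1 4-bromo-2,6-dimethoxyphenol
Product: 2 (4-bromo-2,6-dimethoxyphenoxy)(tert-butyl)dimethylsilane
Conditions: TBSCl (1.2 equiv), imidazole (2.5 equiv), DMF, rt, 12 h
Reagents that add atoms: tert-butyldimethylsilyl chloride, CC(C)(C)[Si](C)(C)Cl
Why: Imidazole-promoted O-silylation masks the acidic phenol so that the aryl bromide can be metalated, and the group can later be removed with fluoride without harming an alkene.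

**Step 2**
Reactants: 2 (4-bromo-2,6-dimethoxyphenoxy)(tert-butyl)dimethylsilane; 3 (S)-propylene oxide
Product: 5 (S)-1-[4-(tert-butyldimethylsilyloxy)-3,5-dimethoxyphenyl]propan-2-ol, via arylmagnesium bromide 4 (not isolated)
Conditions: Mg turnings (1.3 equiv, I2 crystal), THF, reflux, 2 h; then CuI (10 mol %), 3 (1.2 equiv), −30 °C → 0 °C; aq. NH4Cl
Reagents that add atoms: magnesium, [Mg] (found only in intermediate 4)
Why: Copper-catalysed SN2 opening of the epoxide by the Grignard reagent occurs at the unsubstituted CH2, so the stereocentre of 3 is carried unchanged into (S)-5.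

**Step 3**
Reactants: 6 4-allyl-2,6-dimethoxyphenol
Product: 7 2,6-dimethoxy-4-[(E)-prop-1-enyl]phenol
Conditions: RuCl2(PPh3)3 (0.5–1 mol %), EtOH, 80 °C, 6 h; residual Z isomer (≤5 %) removed on AgNO3-impregnated silica
Reagents that add atoms: none
Why: Metal-hydride alkene isomerisation (addition/β-hydride elimination) moves the double bond into conjugation with the arene under thermodynamic control, which strongly favours the E-propenyl isomer.

**Step 4**
Reactants: 5 (S)-1-[4-(tert-butyldimethylsilyloxy)-3,5-dimethoxyphenyl]propan-2-ol; 7 2,6-dimethoxy-4-[(E)-prop-1-enyl]phenol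
Product: 8 tert-butyl{4-[(2R)-2-{2,6-dimethoxy-4-[(E)-prop-1-enyl]phenoxy}propyl]-2,6-dimethoxyphenoxy}dimethylsilane
Conditions: 7 (1.3 equiv), PPh3 (1.5 equiv), DIAD (1.5 equiv), THF (ca. 1 M), 0 °C → rt, 16 h
Reagents that add atoms: none
Why: In this Mitsunobu etherification the phenoxide displaces the alkoxyphosphonium group by SN2 with inversion, turning the (S)-carbinol into the (R)-aryl ether and setting C8'.

**Step 5**
Reactants: 8 TBS-protected ring B/ring C ether
Product: 9 4-[(2R)-2-{2,6-dimethoxy-4-[(E)-prop-1-enyl]phenoxy}propyl]-2,6-dimethoxyphenol (ArBC–OH)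
Conditions: Bu4NF (1.1 equiv), AcOH (1.1 equiv), THF, 0 °C, 30 min
Reagents that add atoms: none
Why: Buffered fluoride desilylation frees the ring B phenol under conditions that affect neither the ether stereocentre nor the E-propenyl group.

**Step 6**
Reactants: 9 ArBC–OH; 10 ethyl bromoacetate
Product: 11 ethyl 2-(ArBC-oxy)acetate
Conditions: K2CO3 (2 equiv), 10 (1.2 equiv), DMF, 50 °C, 6 h
Reagents that add atoms: none
Why: Williamson ether synthesis on the very reactive α-bromo ester works even for a flanked phenoxide and brings in the two carbons that become C8 and C9.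

**Step 7**
Reactants: 11 ethyl 2-(ArBC-oxy)acetate
Product: 12 2-(ArBC-oxy)acetic acid
Conditions: LiOH·H2O (3 equiv), THF/H2O 3:1, rt, 3 h; then 1 M HCl to pH 3
Reagents that add atoms: lithium hydroxide, [Li+].[OH-] (its oxygen ends in the CO2H group)
Why: Saponification of an unhindered ethyl ester is routine here because there is no α-stereocentre to epimerise and no other base-labile group.

**Step 8**
Reactants: 12 2-(ArBC-oxy)acetic acid; 13 (S)-4-benzyloxazolidin-2-one
Product: 15 (S)-4-benzyl-3-[2-(ArBC-oxy)acetyl]oxazolidin-2-one, via mixed pivalic anhydride 14 (not isolated)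
Conditions: PivCl (1.1 equiv), Et3N (2.5 equiv), THF, −20 °C, 1 h; then LiCl (1.1 equiv), 13 (1.05 equiv), −20 °C → rt, 12 h
Reagents that add atoms: pivaloyl chloride, CC(C)(C)C(=O)Cl (its acyl group is found only in intermediate 14)
Why: In this mixed-anhydride N-acylation the LiCl-activated oxazolidinone attacks the unhindered aryloxyacetyl carbonyl rather than the pivaloyl carbonyl, and the auxiliary stereocentre is untouched.

**Step 9 (key step)**
Reactants: 15 (S)-4-benzyl-3-[2-(ArBC-oxy)acetyl]oxazolidin-2-one; 16 3,4,5-trimethoxybenzaldehyde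
Product: 19 (S)-4-benzyl-3-[(2S,3R)-2-(ArBC-oxy)-3-hydroxy-3-(3,4,5-trimethoxyphenyl)propanoyl]oxazolidin-2-one (syn aldol), via Z-dibutylboron enolate 17 (not isolated), via dibutylboron aldolate 18 (not isolated)
Conditions: Bu2BOTf (1.2 equiv), Et3N (1.4 equiv), CH2Cl2, −78 → 0 °C, 1 h; 16 (1.2 equiv), −78 → 0 °C, 3 h; pH 7 buffer, MeOH, 30 % H2O2, 0 °C, 1 h
Reagents that add atoms: dibutylboron triflate, CCCCB(CCCC)OS(=O)(=O)C(F)(F)F (its Bu2B group is found only in intermediates 17 and 18)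
Why: In this Evans syn glycolate aldol the Z-boron enolate reacts through a Zimmerman–Traxler chair whose one face is blocked by the benzyl group of the (S)-auxiliary, so the C7–C8 bond forms 2,3-syn with C8 in the spatial arrangement of the target and C7 as the epimer corrected in step 15.

**Step 10**
Reactants: 19 syn aldol
Product: 20 (S)-4-benzyl-3-[(2S,3R)-2-(ArBC-oxy)-3-(tert-butyldimethylsilyloxy)-3-(3,4,5-trimethoxyphenyl)propanoyl]oxazolidin-2-one
Conditions: TBSOTf (1.5 equiv), 2,6-lutidine (2 equiv), CH2Cl2, 0 °C, 1 h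
Reagents that add atoms: tert-butyldimethylsilyl triflate, CC(C)(C)[Si](C)(C)OS(=O)(=O)C(F)(F)F
Why: Silylation of the C7 hydroxyl under non-nucleophilic base prevents retro-aldol, competing tosylation and oxetane formation during the C9 deoxygenation, and no C–O bond at a stereocentre is broken.

**Step 11**
Reactants: 20 silylated aldol imide
Product: 21 (2R,3R)-2-(ArBC-oxy)-3-(tert-butyldimethylsilyloxy)-3-(3,4,5-trimethoxyphenyl)propan-1-ol
Conditions: LiBH4 (2.5 equiv), H2O (2.5 equiv), Et2O/THF, 0 °C, 2 h; aq. NaOH work-up, 13 recovered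
Reagents that add atoms: none
Why: Reductive cleavage of the imide delivers hydride to the exocyclic carbonyl, releases the auxiliary and leaves both stereocentres alone (the C8 descriptor changes from S to R only because the substituent ranking changes).

**Step 12**
Reactants: 21 primary alcohol
Product: 22 (2R,3R)-2-(ArBC-oxy)-3-(tert-butyldimethylsilyloxy)-3-(3,4,5-trimethoxyphenyl)propyl 4-methylbenzenesulfonate
Conditions: TsCl (1.5 equiv), Et3N (3 equiv), DMAP (0.1 equiv), CH2Cl2, 0 °C → rt, 6 h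
Reagents that add atoms: 4-toluenesulfonyl chloride, Cc1ccc(cc1)S(=O)(=O)Cl
Why: DMAP-catalysed sulfonylation of the only free hydroxyl turns C9–OH into a leaving group without affecting any stereocentre.

**Step 13**
Reactants: 22 primary tosylate
Product: 23 tert-butyl{[(1R,2R)-2-(ArBC-oxy)-1-(3,4,5-trimethoxyphenyl)propyl]oxy}dimethylsilane
Conditions: LiEt3BH (3 equiv, 1 M in THF), THF, 0 °C → rt, 4 h; H2O quench
Reagents that add atoms: none
Why: SN2 displacement of the primary tosylate by the highly nucleophilic triethylborohydride converts C9 into the methyl group by a polar pathway, which avoids the β-aryloxy fragmentation a radical method would risk.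

**Step 14**
Reactants: 23 C7 silyl ether
Product: 24 (1R,2R)-2-(ArBC-oxy)-1-(3,4,5-trimethoxyphenyl)propan-1-ol (threo)
Conditions: Bu4NF (2 equiv, 1 M in THF), THF, rt, 4 h
Reagents that add atoms: none
Why: Fluoride desilylation cleaves only the Si–O bond, so the C7 configuration is retained and no base-sensitive group is present.

**Step 15**
Reactants: 24 threo alcohol
Product: 25 (1S,2R)-2-(ArBC-oxy)-1-(3,4,5-trimethoxyphenyl)propyl 4-nitrobenzoate (erythro)
Conditions: 4-nitrobenzoic acid (3 equiv), PPh3 (3 equiv), DIAD (3 equiv), toluene, −10 °C → rt, 12 h; chromatography or crystallisation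
Reagents that add atoms: 4-nitrobenzoic acid, O=C(O)c1ccc(cc1)[N+](=O)[O-]
Why: In this Mitsunobu inversion the acidic carboxylate displaces the benzylic alkoxyphosphonium by SN2 in a non-polar solvent that disfavours ionisation, turning C7 from R to S, and any retention product can be removed at this ester stage.

**Step 16**
Reactants: 25 erythro 4-nitrobenzoate
Product: 26 (1S,2R)-2-(ArBC-oxy)-1-(3,4,5-trimethoxyphenyl)propan-1-ol (erythro)
Conditions: K2CO3 (0.2 equiv), MeOH/THF 2:1, rt, 2 h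
Reagents that add atoms: none
Why: Base-catalysed transesterification cleaves the acyl–oxygen bond of the activated ester, so the C7–O bond and its S configuration are retained.

**Step 17**
Reactants: 26 erythro alcohol
Product: 27 (1S,2R)-2-(ArBC-oxy)-1-(3,4,5-trimethoxyphenyl)propyl acetate (CNP0157869.1)
Conditions: Ac2O (3 equiv), pyridine (6 equiv), DMAP (0.05 equiv), CH2Cl2, rt, 3 h
Reagents that add atoms: acetic anhydride, CC(=O)OC(C)=O
Why: DMAP-catalysed O-acetylation occurs at oxygen with retention at C7 and gives the (7S,8R,8'R,E) target.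

**Compound list**
1 | 4-bromo-2,6-dimethoxyphenol | COc1cc(Br)cc(OC)c1O | starting material
2 | (4-bromo-2,6-dimethoxyphenoxy)(tert-butyl)dimethylsilane | COc1cc(Br)cc(OC)c1O[Si](C)(C)C(C)(C)C | intermediate
3 | (S)-propylene oxide | C[C@H]1CO1 | starting material
4 | [4-(tert-butyldimethylsilyloxy)-3,5-dimethoxyphenyl]magnesium bromide | COc1cc([Mg]Br)cc(OC)c1O[Si](C)(C)C(C)(C)C | intermediate
5 | (S)-1-[4-(tert-butyldimethylsilyloxy)-3,5-dimethoxyphenyl]propan-2-ol | C[C@H](O)Cc1cc(OC)c(O[Si](C)(C)C(C)(C)C)c(OC)c1 | intermediate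
6 | 4-allyl-2,6-dimethoxyphenol | C=CCc1cc(OC)c(O)c(OC)c1 | starting material
7 | 2,6-dimethoxy-4-[(E)-prop-1-enyl]phenol | C/C=C/c1cc(OC)c(O)c(OC)c1 | intermediate
8 | tert-butyl{4-[(2R)-2-{2,6-dimethoxy-4-[(E)-prop-1-enyl]phenoxy}propyl]-2,6-dimethoxyphenoxy}dimethylsilane | C/C=C/c1cc(OC)c(O[C@H](C)Cc2cc(OC)c(O[Si](C)(C)C(C)(C)C)c(OC)c2)c(OC)c1 | intermediate
9 | 4-[(2R)-2-{2,6-dimethoxy-4-[(E)-prop-1-enyl]phenoxy}propyl]-2,6-dimethoxyphenol (ArBC–OH) | C/C=C/c1cc(OC)c(O[C@H](C)Cc2cc(OC)c(O)c(OC)c2)c(OC)c1 | intermediate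
10 | ethyl bromoacetate | CCOC(=O)CBr | starting material
11 | ethyl 2-(ArBC-oxy)acetate | C/C=C/c1cc(OC)c(O[C@H](C)Cc2cc(OC)c(OCC(=O)OCC)c(OC)c2)c(OC)c1 | intermediate
12 | 2-(ArBC-oxy)acetic acid | C/C=C/c1cc(OC)c(O[C@H](C)Cc2cc(OC)c(OCC(=O)O)c(OC)c2)c(OC)c1 | intermediate
13 | (S)-4-benzyloxazolidin-2-one | O=C1N[C@@H](Cc2ccccc2)CO1 | starting material
14 | 2-(ArBC-oxy)acetic pivalic anhydride | C/C=C/c1cc(OC)c(O[C@H](C)Cc2cc(OC)c(OCC(=O)OC(=O)C(C)(C)C)c(OC)c2)c(OC)c1 | intermediate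
15 | (S)-4-benzyl-3-[2-(ArBC-oxy)acetyl]oxazolidin-2-one | C/C=C/c1cc(OC)c(O[C@H](C)Cc2cc(OC)c(OCC(=O)N3C(=O)OC[C@@H]3Cc4ccccc4)c(OC)c2)c(OC)c1 | intermediate
16 | 3,4,5-trimethoxybenzaldehyde | COc1cc(C=O)cc(OC)c1OC | starting material
17 | (Z)-dibutylboron enolate of 15 | C/C=C/c1cc(OC)c(O[C@H](C)Cc2cc(OC)c(O/C=C(\OB(CCCC)CCCC)N3C(=O)OC[C@@H]3Cc4ccccc4)c(OC)c2)c(OC)c1 | intermediate
18 | dibutylboron aldolate (O-BBu2 derivative of 19) | C/C=C/c1cc(OC)c(O[C@H](C)Cc2cc(OC)c(O[C@H](C(=O)N3C(=O)OC[C@@H]3Cc4ccccc4)[C@H](OB(CCCC)CCCC)c5cc(OC)c(OC)c(OC)c5)c(OC)c2)c(OC)c1 | intermediate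
19 | (S)-4-benzyl-3-[(2S,3R)-2-(ArBC-oxy)-3-hydroxy-3-(3,4,5-trimethoxyphenyl)propanoyl]oxazolidin-2-one | C/C=C/c1cc(OC)c(O[C@H](C)Cc2cc(OC)c(O[C@H](C(=O)N3C(=O)OC[C@@H]3Cc4ccccc4)[C@H](O)c5cc(OC)c(OC)c(OC)c5)c(OC)c2)c(OC)c1 | intermediate
20 | (S)-4-benzyl-3-[(2S,3R)-2-(ArBC-oxy)-3-(tert-butyldimethylsilyloxy)-3-(3,4,5-trimethoxyphenyl)propanoyl]oxazolidin-2-one | C/C=C/c1cc(OC)c(O[C@H](C)Cc2cc(OC)c(O[C@H](C(=O)N3C(=O)OC[C@@H]3Cc4ccccc4)[C@H](O[Si](C)(C)C(C)(C)C)c5cc(OC)c(OC)c(OC)c5)c(OC)c2)c(OC)c1 | intermediate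
21 | (2R,3R)-2-(ArBC-oxy)-3-(tert-butyldimethylsilyloxy)-3-(3,4,5-trimethoxyphenyl)propan-1-ol | C/C=C/c1cc(OC)c(O[C@H](C)Cc2cc(OC)c(O[C@H](CO)[C@H](O[Si](C)(C)C(C)(C)C)c3cc(OC)c(OC)c(OC)c3)c(OC)c2)c(OC)c1 | intermediate
22 | (2R,3R)-2-(ArBC-oxy)-3-(tert-butyldimethylsilyloxy)-3-(3,4,5-trimethoxyphenyl)propyl 4-methylbenzenesulfonate | C/C=C/c1cc(OC)c(O[C@H](C)Cc2cc(OC)c(O[C@H](COS(=O)(=O)c3ccc(C)cc3)[C@H](O[Si](C)(C)C(C)(C)C)c4cc(OC)c(OC)c(OC)c4)c(OC)c2)c(OC)c1 | intermediate
23 | tert-butyl{[(1R,2R)-2-(ArBC-oxy)-1-(3,4,5-trimethoxyphenyl)propyl]oxy}dimethylsilane | C/C=C/c1cc(OC)c(O[C@H](C)Cc2cc(OC)c(O[C@H](C)[C@H](O[Si](C)(C)C(C)(C)C)c3cc(OC)c(OC)c(OC)c3)c(OC)c2)c(OC)c1 | intermediate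
24 | (1R,2R)-2-(ArBC-oxy)-1-(3,4,5-trimethoxyphenyl)propan-1-ol (threo) | C/C=C/c1cc(OC)c(O[C@H](C)Cc2cc(OC)c(O[C@H](C)[C@H](O)c3cc(OC)c(OC)c(OC)c3)c(OC)c2)c(OC)c1 | intermediate
25 | (1S,2R)-2-(ArBC-oxy)-1-(3,4,5-trimethoxyphenyl)propyl 4-nitrobenzoate | C/C=C/c1cc(OC)c(O[C@H](C)Cc2cc(OC)c(O[C@H](C)[C@@H](OC(=O)c3ccc(cc3)[N+](=O)[O-])c4cc(OC)c(OC)c(OC)c4)c(OC)c2)c(OC)c1 | intermediate
26 | (1S,2R)-2-(ArBC-oxy)-1-(3,4,5-trimethoxyphenyl)propan-1-ol (erythro) | C/C=C/c1cc(OC)c(O[C@H](C)Cc2cc(OC)c(O[C@H](C)[C@@H](O)c3cc(OC)c(OC)c(OC)c3)c(OC)c2)c(OC)c1 | intermediate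
27 | (1S,2R)-2-(ArBC-oxy)-1-(3,4,5-trimethoxyphenyl)propyl acetate (CNP0157869.1) | C/C=C/c1cc(OC)c(O[C@H](C)Cc2cc(OC)c(O[C@H](C)[C@@H](OC(C)=O)c3cc(OC)c(OC)c(OC)c3)c(OC)c2)c(OC)c1 | target

**Step count**
Total steps: 17.
Longest linear sequence: 16 steps (1 → 27 through steps 1, 2 and 4–17). Step 3 is a one-step side branch.

**Three steps most likely to fail**

**Step 4.** This is a Mitsunobu etherification of a flanked, weakly acidic 2,6-dimethoxyphenol with an unactivated homobenzylic secondary alcohol.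
- Risks: slow coupling, elimination to the styrene, or aryl participation that erodes the inversion.
- Fallback: form the C8'–O bond on an activated lactate carbon and close the fragment by a C–C coupling instead. It sets out from 7 and comes back at 8.
- Mitsunobu reaction of 7 with ethyl (S)-lactate (PPh3, DIAD, THF, 0 °C to rt; clean inversion next to the ester) gives ethyl (R)-2-{2,6-dimethoxy-4-[(E)-prop-1-enyl]phenoxy}propanoate F1.
- LiAlH4 (THF, 0 °C) then gives (R)-2-{2,6-dimethoxy-4-[(E)-prop-1-enyl]phenoxy}propan-1-ol F2.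
- TsCl in pyridine gives (R)-2-{2,6-dimethoxy-4-[(E)-prop-1-enyl]phenoxy}propyl 4-methylbenzenesulfonate F3.
- The Grignard reagent 4 of step 2 displaces the primary tosylate under Li2CuCl4 catalysis (5 mol %, THF, −20 °C to rt). The stereocentre is not touched, and the product is 8.

**Step 9.** This is boron enolisation of a large polyether imide.
- Risks: the many ether oxygens can tie up Bu2BOTf, the peroxide work-up meets an electron-rich styrene, and the diastereomer ratio may suffer.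
- Fallback: keep the same C7–C8 aldol bond but change the auxiliary class and the enolate metal, with a non-oxidative work-up. It sets out from 12 and comes back at 21.
- Acid 12 is coupled with (S)-4-benzyl-1,3-thiazolidine-2-thione (EDC·HCl, DMAP cat., CH2Cl2) to give (S)-1-(4-benzyl-2-thioxothiazolidin-3-yl)-2-(ArBC-oxy)ethan-1-one F4.
- Soft enolisation with TiCl4 (1.05 equiv), iPr2NEt (1.1 equiv) and N-methylpyrrolidinone (1 equiv) in CH2Cl2 at 0 °C, followed by 16 at −78 to 0 °C, gives the Evans-type syn (2S,3R) aldol thiazolidinethione F5.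
- TBSOTf and 2,6-lutidine give its C7 silyl ether F6.
- NaBH4 (THF/EtOH, 0 °C) removes the very labile thione auxiliary to give 21.

**Step 15.** This is an SN2 inversion at an electron-rich, hindered benzylic carbinol.
- Risks: partial ionisation with loss of stereochemical fidelity, or elimination to the enol ether.
- Fallback: replace the displacement by oxidation and chelation-controlled reduction. It sets out from 24 and comes back at 26, skipping steps 15 and 16.
- Dess–Martin periodinane (NaHCO3, CH2Cl2, 0 °C) gives (R)-2-(ArBC-oxy)-1-(3,4,5-trimethoxyphenyl)propan-1-one F7.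
- Zn(BH4)2 (Et2O, −78 to −20 °C) reduces the five-membered zinc chelate of the carbonyl and aryloxy oxygens from the face that carries H rather than CH3. This gives the erythro (1S,2R) alcohol 26.

**Further compounds**
F1 | step 4 | ethyl (R)-2-{2,6-dimethoxy-4-[(E)-prop-1-enyl]phenoxy}propanoate | C/C=C/c1cc(OC)c(O[C@H](C)C(=O)OCC)c(OC)c1
F2 | step 4 | (R)-2-{2,6-dimethoxy-4-[(E)-prop-1-enyl]phenoxy}propan-1-ol | C/C=C/c1cc(OC)c(O[C@H](C)CO)c(OC)c1
F3 | step 4 | (R)-2-{2,6-dimethoxy-4-[(E)-prop-1-enyl]phenoxy}propyl 4-methylbenzenesulfonate | C/C=C/c1cc(OC)c(O[C@H](C)COS(=O)(=O)c2ccc(C)cc2)c(OC)c1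
F4 | step 9 | (S)-1-(4-benzyl-2-thioxothiazolidin-3-yl)-2-(ArBC-oxy)ethan-1-one | C/C=C/c1cc(OC)c(O[C@H](C)Cc2cc(OC)c(OCC(=O)N3C(=S)SC[C@@H]3Cc4ccccc4)c(OC)c2)c(OC)c1
F5 | step 9 | (2S,3R)-1-[(S)-4-benzyl-2-thioxothiazolidin-3-yl]-2-(ArBC-oxy)-3-hydroxy-3-(3,4,5-trimethoxyphenyl)propan-1-one | C/C=C/c1cc(OC)c(O[C@H](C)Cc2cc(OC)c(O[C@H](C(=O)N3C(=S)SC[C@@H]3Cc4ccccc4)[C@H](O)c5cc(OC)c(OC)c(OC)c5)c(OC)c2)c(OC)c1
F6 | step 9 | (2S,3R)-1-[(S)-4-benzyl-2-thioxothiazolidin-3-yl]-2-(ArBC-oxy)-3-(tert-butyldimethylsilyloxy)-3-(3,4,5-trimethoxyphenyl)propan-1-one | C/C=C/c1cc(OC)c(O[C@H](C)Cc2cc(OC)c(O[C@H](C(=O)N3C(=S)SC[C@@H]3Cc4ccccc4)[C@H](O[Si](C)(C)C(C)(C)C)c5cc(OC)c(OC)c(OC)c5)c(OC)c2)c(OC)c1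
F7 | step 15 | (R)-2-(ArBC-oxy)-1-(3,4,5-trimethoxyphenyl)propan-1-one | C/C=C/c1cc(OC)c(O[C@H](C)Cc2cc(OC)c(O[C@H](C)C(=O)c3cc(OC)c(OC)c(OC)c3)c(OC)c2)c(OC)c1
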